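Everything rests on cutting the CH2–CH2 bond between C11 (the methylene on decalin C9) and C12 (the methylene on C13 of the dienyl butenolide). The key step, a nickel-catalysed reductive cross-electrophile coupling, joins a primary C11 iodide carrying the finished, unprotected decalin triol to the C12 allylic acetate of the complete ylidenebutenolide and should give the target directly. It exploits C12 as the only unsubstituted terminus of the pentadienyl system C12–C16 that ends at furanone C5. The iodo-triol comes from (+)-larixol (Norrish cleavage to a C9=C11 alkene, O6-directed C18–H silylation, hydroboration that sets C9); the ten-carbon acetate comes from prenal and 4-methylbutenolide.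

Key step: step 11

Remark: labdane-type numbering is used (decalin C1–C10; C11 on C9; C17 = methyl on C8; C18 = 4α carbon; C19 = 4β methyl; C20 = 10β methyl; side chain C11–C12–C13(CH3)=C14–C15=C16, with C16–C19 in the furanone). All decalin compounds have 5α-H, 10β-CH3 (trans-decalin).
Assumption: (+)-larixol (13S), 4-methylfuran-2(5H)-one and 3-methylbut-2-enal are bought; C13 of larixol is excised in step 3, so its configuration has no consequence.

Step 1
Reactants: 1 (+)-larixol, labda-8(17),14-diene-6α,13S-diol
Product: 2 8α,17-epoxylabd-14-ene-6α,13S-diol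
Conditions: mCPBA (1.05 equiv), NaHCO3, CH2Cl2, 0 °C
Reagents that add atoms: 3-chloroperoxybenzoic acid, OOC(=O)c1cccc(Cl)c1
Why: Prilezhaev epoxidation should take the 1,1-disubstituted C8=C17 alkene far faster than the vinyl group, and the peracid should approach from the α face because the β face is screened by the axial 10β-methyl (C20), which places the oxygen 8α (equatorial) and sets C8.

Step 2
Reactants: 2 8α,17-epoxylabd-14-ene-6α,13S-diol
Product: 3 labd-14-ene-6α,8α,13S-triol
Conditions: LiAlH4, THF, 65 °C; aqueous NaOH work-up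
Reagents that add atoms: none
Why: Hydride should open the spiro-epoxide by SN2 attack at the primary C17, which turns C17 into the axial 8β-methyl and leaves the equatorial tertiary 8α-OH without touching the C8 configuration set in step 1.

Step 3
Reactants: 3 labd-14-ene-6α,8α,13S-triol
Product: 5 6α,8α-dihydroxy-14,15-dinorlabdan-13-one, via pentaol 4 (not isolated)
Conditions: OsO4 (2 mol %), NaIO4 (4 equiv), 2,6-lutidine, dioxane–H2O 3:1, 25 °C
Reagents that add atoms: none
Why: Lemieux–Johnson oxidation should dihydroxylate the only alkene and periodate should then cleave both C–C bonds of the 13,14,15-triol array (glycol, then α-hydroxy aldehyde), leaving C13 as a methyl ketone with its own oxygen, while the ring hydroxyls at C6 and C8 are not vicinal and survive.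

Step 4
Reactants: 5 6α,8α-dihydroxy-14,15-dinorlabdan-13-one
Product: 6 12,13,14,15,16-pentanorlabd-9(11)-ene-6α,8α-diol
Conditions: hν (medium-pressure Hg lamp, Pyrex), degassed hexane, 20 °C
Reagents that add atoms: none
Why: Norrish type II fragmentation of the open-chain ketone should abstract the tertiary γ-hydrogen at C9 through a six-membered transition state and cleave C11–C12 of the 1,4-biradical, giving the exocyclic C9=C11 alkene and acetone enol without touching the C8 carbinol.

Step 5
Reactants: 6 12,13,14,15,16-pentanorlabd-9(11)-ene-6α,8α-diol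
Product: 8 6α-O,18-C-(diethylsilanediyl)-12,13,14,15,16-pentanorlabd-9(11)-en-8α-ol (six-membered oxasilinane O6–SiEt2–C18), via hydrosilyl ether 7 (not isolated)
Conditions: Et2SiH2 (1.2 equiv), [Ir(cod)OMe]2 (0.5 mol %), THF, 25 °C, evaporate; then [Rh(cod)Cl]2 (2 mol %), Xantphos (4.4 mol %), norbornene (1.5 equiv), THF, 100 °C
Reagents that add atoms: diethylsilane, CC[SiH2]CC
Why: Iridium-catalysed dehydrogenative silylation should take the secondary 6α-OH in preference to the tertiary 8α-OH, and the rhodium/Xantphos-catalysed intramolecular silylation of a primary C–H bond δ to oxygen should reach only C18, whose equatorial C4–C18 bond is syn-parallel to the equatorial C6–O bond so that the oxasilinane closes as a third chair (C19 and C20 cannot), which sets the C4 stereocentre; the C9=C11 alkene has no allylic hydrogen and two quaternary neighbours and should stay out of isomerisation and hydrosilylation.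

Step 6
Reactants: 8 6α-O,18-C-(diethylsilanediyl)-12,13,14,15,16-pentanorlabd-9(11)-en-8α-ol
Product: 9 12,13,14,15,16-pentanorlabd-9(11)-ene-6α,8α,18-triol
Conditions: 30% H2O2, KHCO3, KF, THF–MeOH 1:1, 50 °C
Reagents that add atoms: hydrogen peroxide, OO
Why: Tamao–Fleming oxidation of the alkoxysilane should convert the C18–Si bond into C18–OH and release O6 by hydrolysis, conditions under which an unactivated alkene and a tertiary alcohol are inert.

Step 7
Reactants: 9 12,13,14,15,16-pentanorlabd-9(11)-ene-6α,8α,18-triol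
Product: 11 11-iodo-12,13,14,15,16-pentanorlabdane-6α,8α,18-triol (9α-H), via alkylborane 10 (not isolated)
Conditions: 9-BBN (4.5 equiv), THF, 65 °C; then NaOMe/MeOH, I2, 0 °C to 25 °C; aq. Na2S2O3
Reagents that add atoms: iodine, II
Why: Hydroboration should place boron on the terminal C11 and deliver hydrogen to C9 from the α face, because the β face is blocked by the two flanking axial methyls C17 and C20, which sets 9α-H with the CH2 group β (equatorial); the hydroxyls are only transiently O-borylated by the excess reagent and are freed by methanolysis, and base-induced iodinolysis of the borane (Brown) should cleave the primary B–C11 bond, since backside attack at the bicyclic bridgehead carbons of 9-BBN is not possible.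

Step 8
Reactants: 12 4-methylfuran-2(5H)-one; 13 3-methylbut-2-enal (prenal)
Product: 16 (5Z)-4-methyl-5-(3-methylbut-2-en-1-ylidene)furan-2(5H)-one, via silyloxyfuran 14 (not isolated), via aldol silyl ether 15 (not isolated)
Conditions: TBSOTf (1.1 equiv), Et3N, CH2Cl2, 0 °C; 13, TBSOTf (10 mol %), −78 °C; then DBU, −78 °C to 25 °C
Reagents that add atoms: none
Why: Soft enolisation should give the 2-silyloxyfuran, whose C5 adds 1,2 to prenal in a vinylogous Mukaiyama aldol reaction with silyl transfer to the aldolate, and DBU should then remove the C5 proton and expel silanolate (E1cB) to the Z-ylidene, the E isomer being disfavoured by allylic strain with the 4-methyl group.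

Step 9
Reactants: 16 (5Z)-4-methyl-5-(3-methylbut-2-en-1-ylidene)furan-2(5H)-one
Product: 17 (5Z)-5-[(2E)-4-hydroxy-3-methylbut-2-en-1-ylidene]-4-methylfuran-2(5H)-one
Conditions: SeO2 (0.5 equiv), t-BuOOH (2 equiv), salicylic acid (10 mol %), CH2Cl2, 25 °C
Reagents that add atoms: selenium dioxide, O=[Se]=O (oxygen-transfer agent); tert-butyl hydroperoxide, CC(C)(C)OO (stoichiometric oxygen source)
Why: Riley allylic oxidation (ene reaction, then [2,3]-sigmatropic shift) should act at the more substituted end of the terminal C13=C14 alkene and on the methyl trans to the chain, as with other gem-dimethyl olefins, so that the new CH2OH is C12 with 13E geometry, while the C17 methyl on the electron-poor lactone alkene should react much more slowly.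

Step 10
Reactants: 17 (5Z)-5-[(2E)-4-hydroxy-3-methylbut-2-en-1-ylidene]-4-methylfuran-2(5H)-one
Product: 18 (2E)-2-methyl-4-[(2Z)-3-methyl-5-oxofuran-2(5H)-ylidene]but-2-en-1-yl acetate
Conditions: Ac2O, pyridine, DMAP (5 mol %), CH2Cl2, 0 °C
Reagents that add atoms: acetic anhydride, CC(=O)OC(C)=O
Why: Acylation of a primary allylic alcohol under mild amine conditions should leave the enol lactone and both double-bond geometries untouched.

Step 11
Reactants: 11 11-iodo-12,13,14,15,16-pentanorlabdane-6α,8α,18-triol; 18 (2E)-2-methyl-4-[(2Z)-3-methyl-5-oxofuran-2(5H)-ylidene]but-2-en-1-yl acetate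
Product: 19 target, (5Z)-4-methyl-5-[(2E)-3-methyl-4-(6α,8α,18-trihydroxy-12,13,14,15,16-pentanorlabdan-11-yl)but-2-en-1-ylidene]furan-2(5H)-one
Conditions: NiCl2·glyme (10 mol %), 4,4′,4″-tri-tert-butyl-2,2′:6′,2″-terpyridine (10 mol %), Zn dust (2.5 equiv), DMA–THF, 30 °C, slow addition of 18 (1.5 equiv)
Reagents that add atoms: none
Why: Ni(0) should add oxidatively to allylic acetate 18 to give an η3-allylnickel that extends as a pentadienyl unit from C12 to C16, while zinc-reduced nickel abstracts iodine from 11 to give the primary C11 radical, which is captured at nickel and reductively eliminated onto C12, zinc turning the catalyst over. The closest known reaction type is the nickel-catalysed reductive allylation of unactivated alkyl halides with allylic acetates or carbonates, which couples at the less hindered allyl terminus with E selectivity and tolerates esters and free hydroxyl groups. No ring is closed and no stereocentre is created; C9, set in step 7, lies one carbon from the radical site and is not touched. The step needs regioselectivity for C12 over C14 and C16, which the substrate secures because C12 is the only CH2 terminus, coupling at C14 would break conjugation with the furanone and coupling at C16 would build a quaternary oxygen-bearing carbon. It needs retention of the 13E and 15Z geometries, secured by starting from the syn,syn (W-shaped) allyl complex that is also the thermodynamically preferred one, and cross- over homo-coupling, secured by the two different activation modes (two-electron for the acetate, halogen abstraction for the iodide) and the slow addition of 18. Acetate is chosen over carbonate so that no alkoxide is released next to the enol lactone.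

Compound list
1 | (+)-larixol, labda-8(17),14-diene-6α,13S-diol | C=C[C@@](C)(O)CC[C@@H]1[C@@]2(C)CCCC(C)(C)[C@@H]2[C@@H](O)CC1=C | starting material
2 | 8α,17-epoxylabd-14-ene-6α,13S-diol | C=C[C@@](C)(O)CC[C@@H]1[C@@]2(C)CCCC(C)(C)[C@@H]2[C@@H](O)C[C@@]1(C3)O3 | intermediate
3 | labd-14-ene-6α,8α,13S-triol | C=C[C@@](C)(O)CC[C@@H]1[C@@]2(C)CCCC(C)(C)[C@@H]2[C@@H](O)C[C@@]1(C)O | intermediate
4 | labdane-6α,8α,13,14,15-pentaol (14-epimers) | OCC(O)[C@@](C)(O)CC[C@@H]1[C@@]2(C)CCCC(C)(C)[C@@H]2[C@@H](O)C[C@@]1(C)O | intermediate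
5 | 6α,8α-dihydroxy-14,15-dinorlabdan-13-one | CC(=O)CC[C@@H]1[C@@]2(C)CCCC(C)(C)[C@@H]2[C@@H](O)C[C@@]1(C)O | intermediate
6 | 12,13,14,15,16-pentanorlabd-9(11)-ene-6α,8α-diol | C=C1[C@@]2(C)CCCC(C)(C)[C@@H]2[C@@H](O)C[C@@]1(C)O | intermediate
7 | 6α-(diethylsilyloxy)-12,13,14,15,16-pentanorlabd-9(11)-en-8α-ol | C=C1[C@@]2(C)CCCC(C)(C)[C@@H]2[C@@H](O[SiH](CC)CC)C[C@@]1(C)O | intermediate
8 | 6α-O,18-C-(diethylsilanediyl)-12,13,14,15,16-pentanorlabd-9(11)-en-8α-ol | C=C1[C@@]2(C)CCC[C@@](C)(C[Si]3(CC)CC)[C@@H]2[C@@H](O3)C[C@@]1(C)O | intermediate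
9 | 12,13,14,15,16-pentanorlabd-9(11)-ene-6α,8α,18-triol | C=C1[C@@]2(C)CCC[C@@](C)(CO)[C@@H]2[C@@H](O)C[C@@]1(C)O | intermediate
10 | 11-(9-borabicyclo[3.3.1]nonan-9-yl)-12,13,14,15,16-pentanorlabdane-6α,8α,18-triol (9α-H) | C(B1C2CCCC1CCC2)[C@@H]1[C@@]2(C)CCC[C@@](C)(CO)[C@@H]2[C@@H](O)C[C@@]1(C)O | intermediate
11 | 11-iodo-12,13,14,15,16-pentanorlabdane-6α,8α,18-triol (9α-H) | IC[C@@H]1[C@@]2(C)CCC[C@@](C)(CO)[C@@H]2[C@@H](O)C[C@@]1(C)O | intermediate
12 | 4-methylfuran-2(5H)-one | CC1=CC(=O)OC1 | starting material
13 | 3-methylbut-2-enal (prenal) | CC(C)=CC=O | starting material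
14 | tert-butyl(dimethyl)[(4-methylfuran-2-yl)oxy]silane | Cc1coc(O[Si](C)(C)C(C)(C)C)c1 | intermediate
15 | 5-[1-(tert-butyldimethylsilyloxy)-3-methylbut-2-en-1-yl]-4-methylfuran-2(5H)-one (diastereomers) | CC1=CC(=O)OC1C(O[Si](C)(C)C(C)(C)C)C=C(C)C | intermediate
16 | (5Z)-4-methyl-5-(3-methylbut-2-en-1-ylidene)furan-2(5H)-one | CC1=CC(=O)O/C1=C\C=C(C)C | intermediate
17 | (5Z)-5-[(2E)-4-hydroxy-3-methylbut-2-en-1-ylidene]-4-methylfuran-2(5H)-one | CC1=CC(=O)O/C1=C\C=C(/C)CO | intermediate
18 | (2E)-2-methyl-4-[(2Z)-3-methyl-5-oxofuran-2(5H)-ylidene]but-2-en-1-yl acetate | CC1=CC(=O)O/C1=C\C=C(/C)COC(C)=O | intermediate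
19 | (5Z)-4-methyl-5-[(2E)-3-methyl-4-(6α,8α,18-trihydroxy-12,13,14,15,16-pentanorlabdan-11-yl)but-2-en-1-ylidene]furan-2(5H)-one | CC1=CC(=O)O/C1=C\C=C(/C)CC[C@@H]1[C@@]2(C)CCC[C@@](C)(CO)[C@@H]2[C@@H](O)C[C@@]1(C)O | target

Total step count: 11. Longest linear sequence: 8 steps (steps 1–7, then step 11).

Steps most likely to fail

Step 11. The hindered C11 radical may be captured too slowly, so that reductive dimerisation or hydrogenolysis of the allyl partner takes over. The allylnickel may also isomerise (syn/anti, or by sliding along C12–C16) and erode the 13E geometry, and low-valent nickel or zinc may attack the enol lactone. The fallback sets out from 9 and comes back at 19. It forms the same C11–C12 bond by a copper-catalysed SN2 alkylation without a π-allyl intermediate and builds the butenolide afterwards. Triol 9 would be persilylated (TESOTf, 2,6-lutidine) to the tris(triethylsilyl) ether F1; 9-BBN would give the alkylborane F2, NaOMe/I2 the iodide F3, and t-BuLi (Et2O, −78 °C) the alkyllithium F4. Propargyl alcohol would be carbometallated (Me3Al, Cp2ZrCl2; then I2) to (E)-3-iodo-2-methylprop-2-en-1-ol F5, coupled with trimethylsilylacetylene (PdCl2(PPh3)2, CuI, Et3N) to the enynol F6 and brominated (CBr4, PPh3) to the allylic bromide F7. After transmetalation with MgBr2, F4 would be alkylated by F7 under Li2CuCl4 catalysis to the silylated enyne F8. TBAF would remove all four silyl groups to give the enyne triol F9. Pd/Cu-catalysed coupling of F9 with (Z)-3-iodobut-2-enoic acid F10 (from but-2-ynoic acid, NaI, AcOH), followed in the same flask by 5-exo-dig lactonisation, would close the (Z)-ylidenebutenolide and give 19.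

Step 5. Rhodium hydride or silyl species may hydrosilylate or hydrogenate the C9=C11 alkene, the tertiary allylic 8-OH may be silylated and divert the catalyst, or C–H cleavage at the neopentyl-type methyl may be too slow. The fallback sets out from 6 and comes back at 9; it is a Barton nitrite photolysis that uses the same O6/C18 proximity. NOCl in pyridine (−20 °C) would give the 6α-nitrite F11. Irradiation (benzene, Pyrex) would move NO to C18 by 1,5-hydrogen transfer, the nitroso compound being isolated as the 18-oxime F12. TiCl3/NH4OAc would cleave the oxime to the 18-aldehyde F13 (present as its 6α,18-lactol), and NaBH4 would give triol 9.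

Step 9. The selenium electrophile may attack the dienyl enol ester in other ways (1,4-oxidation, oligomerisation), the alcohol may be over-oxidised to the enal, or the three allylic methyl groups may not be differentiated. The fallback sets out from 12 and comes back at 17; it brings the oxygen in with the aldehyde. 1-(tert-Butyldimethylsilyloxy)propan-2-one (bought) and triethyl phosphonoacetate (NaH, THF; Horner–Wadsworth–Emmons) would give the (E)-ester F14. DIBAL-H would give the allylic alcohol F15 and MnO2 the enal F16. The one-pot procedure of step 8, run with 12 and F16, would give, through the aldol bis-silyl ether F17, the silyl ether F18, and HF·pyridine would give 17.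

Further compounds
F1 | step 11 | 6α,8α,18-tris(triethylsilyloxy)-12,13,14,15,16-pentanorlabd-9(11)-ene | C=C1[C@@]2(C)CCC[C@@](C)(CO[Si](CC)(CC)CC)[C@@H]2[C@@H](O[Si](CC)(CC)CC)C[C@@]1(C)O[Si](CC)(CC)CC
F2 | step 11 | 11-(9-borabicyclo[3.3.1]nonan-9-yl)-6α,8α,18-tris(triethylsilyloxy)-12,13,14,15,16-pentanorlabdane | C(B1C2CCCC1CCC2)[C@@H]1[C@@]2(C)CCC[C@@](C)(CO[Si](CC)(CC)CC)[C@@H]2[C@@H](O[Si](CC)(CC)CC)C[C@@]1(C)O[Si](CC)(CC)CC
F3 | step 11 | 11-iodo-6α,8α,18-tris(triethylsilyloxy)-12,13,14,15,16-pentanorlabdane | IC[C@@H]1[C@@]2(C)CCC[C@@](C)(CO[Si](CC)(CC)CC)[C@@H]2[C@@H](O[Si](CC)(CC)CC)C[C@@]1(C)O[Si](CC)(CC)CC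
F4 | step 11 | 11-lithio-6α,8α,18-tris(triethylsilyloxy)-12,13,14,15,16-pentanorlabdane | [Li]C[C@@H]1[C@@]2(C)CCC[C@@](C)(CO[Si](CC)(CC)CC)[C@@H]2[C@@H](O[Si](CC)(CC)CC)C[C@@]1(C)O[Si](CC)(CC)CC
F5 | step 11 | (E)-3-iodo-2-methylprop-2-en-1-ol | OC/C(C)=C/I
F6 | step 11 | (E)-2-methyl-5-(trimethylsilyl)pent-2-en-4-yn-1-ol | OC/C(C)=C/C#C[Si](C)(C)C
F7 | step 11 | (E)-(5-bromo-4-methylpent-3-en-1-yn-1-yl)trimethylsilane | BrC/C(C)=C/C#C[Si](C)(C)C
F8 | step 11 | (E)-11-[2-methyl-5-(trimethylsilyl)pent-2-en-4-yn-1-yl]-6α,8α,18-tris(triethylsilyloxy)-12,13,14,15,16-pentanorlabdane | C[Si](C)(C)C#C\C=C(/C)CC[C@@H]1[C@@]2(C)CCC[C@@](C)(CO[Si](CC)(CC)CC)[C@@H]2[C@@H](O[Si](CC)(CC)CC)C[C@@]1(C)O[Si](CC)(CC)CC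
F9 | step 11 | (E)-11-(2-methylpent-2-en-4-yn-1-yl)-12,13,14,15,16-pentanorlabdane-6α,8α,18-triol | C#C\C=C(/C)CC[C@@H]1[C@@]2(C)CCC[C@@](C)(CO)[C@@H]2[C@@H](O)C[C@@]1(C)O
F10 | step 11 | (Z)-3-iodobut-2-enoic acid | C/C(I)=C/C(=O)O
F11 | step 5 | 8α-hydroxy-12,13,14,15,16-pentanorlabd-9(11)-en-6α-yl nitrite | C=C1[C@@]2(C)CCCC(C)(C)[C@@H]2[C@@H](ON=O)C[C@@]1(C)O
F12 | step 5 | 6α,8α-dihydroxy-12,13,14,15,16-pentanorlabd-9(11)-en-18-al oxime | C=C1[C@@]2(C)CCC[C@@](C)(C=NO)[C@@H]2[C@@H](O)C[C@@]1(C)O
F13 | step 5 | 6α,8α-dihydroxy-12,13,14,15,16-pentanorlabd-9(11)-en-18-al (open form of the 6α,18-lactol) | C=C1[C@@]2(C)CCC[C@@](C)(C=O)[C@@H]2[C@@H](O)C[C@@]1(C)O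
F14 | step 9 | ethyl (E)-4-(tert-butyldimethylsilyloxy)-3-methylbut-2-enoate | CCOC(=O)/C=C(\C)CO[Si](C)(C)C(C)(C)C
F15 | step 9 | (E)-4-(tert-butyldimethylsilyloxy)-3-methylbut-2-en-1-ol | OC/C=C(\C)CO[Si](C)(C)C(C)(C)C
F16 | step 9 | (E)-4-(tert-butyldimethylsilyloxy)-3-methylbut-2-enal | O=C/C=C(\C)CO[Si](C)(C)C(C)(C)C
F17 | step 9 | 5-[(2E)-1,4-bis(tert-butyldimethylsilyloxy)-3-methylbut-2-en-1-yl]-4-methylfuran-2(5H)-one (diastereomers) | CC1=CC(=O)OC1C(O[Si](C)(C)C(C)(C)C)/C=C(\C)CO[Si](C)(C)C(C)(C)C
F18 | step 9 | (5Z)-5-[(2E)-4-(tert-butyldimethylsilyloxy)-3-methylbut-2-en-1-ylidene]-4-methylfuran-2(5H)-one | CC1=CC(=O)O/C1=C\C=C(/C)CO[Si](C)(C)C(C)(C)C
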